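**Plan**

- Numbering used throughout: carbocycle C1 (carries the side chain), C2 (CH2), C3 (CHCl), C4 (C(Me)OH), C5 (CH–O-angelate), C6 (CH–OH); side chain C7 (=CH2), C8 (CH–O-angelate), C9, C10–C11 (epoxide).
- Cuts, late to early: the C10–C11 epoxide oxygen, C9=C10 (cross-metathesis), C8–C9 (allylboration), C7=CH2, both esters; then the ring chlorohydrin back to the 3,4-epoxide and the C5 allylic alcohol of a 2-methylcyclohex-2-enone whose O6 is tied to C8 as a cis-fused γ-lactone.
- The enone unit C5(=O)–C4(Me)=C3 next to C2H2 is the retron for alkyne insertion into a cyclobutanone: cutting C2–C3 and C4–C5 leaves the four-membered ring C5–C6–C1–C2 (a prochiral 3-substituted cyclobutanone) and a propyne unit C3–C4–Me.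
- Forward order: four-membered ring ([2+2] of dichloroketene), six-membered ring (strain-release ring expansion), temporary lactone ring, then the chain C8–C11.
- Stereochemistry: C1 from the chiral nickel catalyst (desymmetrisation); C6 from intramolecular SN2 lactonisation (cis to C1); C5 from hydride attack anti to the C6–O bond; C3/C4 from hydroxyl-directed epoxidation and anti opening by chloride; C8 and C10 from catalyst control.

Key step: step 4

Remark: step 4 is written for the ligand enantiomer that gives the configuration drawn, while the absolute sense of induction of the other two chiral catalysts (steps 15, 18) is assigned from the accepted transition-state models; the sense of all three would be confirmed on the first run, and both enantiomers of each catalyst are available.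

**Route**

Step 1
Reactants: 1 tert-butyl but-3-enoate; 2 trichloroacetyl chloride
Product: 4 rac-tert-butyl 2-(2,2-dichloro-3-oxocyclobutyl)acetate, via dichloroketene 3 (not isolated)
Conditions: Zn dust (activated), DME, Et2O, ultrasound, 15–25 °C, slow addition of 2
Reagents that add atoms: none
Why: Zinc reduces 2 to dichloroketene, which should add to the unactivated terminal alkene in a thermal [2+2] ketene–alkene cycloaddition with the carbonyl carbon bonding to the CH2 terminus, giving the 2,2-dichloro-3-substituted cyclobutanone (racemic, the stereocentre is erased in step 2).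

Step 2
Reactants: 4 rac-tert-butyl 2-(2,2-dichloro-3-oxocyclobutyl)acetate
Product: 5 tert-butyl 2-(3-oxocyclobutyl)acetate
Conditions: Zn dust, AcOH, 25–50 °C
Reagents that add atoms: none
Why: Reductive dehalogenation of the α,α-dichloro ketone by zinc in acetic acid should remove both chlorines and leave the achiral, prochiral 3-substituted cyclobutanone with the tert-butyl ester intact.

Step 3
Reactants: 6 prop-1-yn-1-ylmagnesium bromide; 7 benzylchlorodimethylsilane
Product: 8 benzyldimethyl(prop-1-yn-1-yl)silane
Conditions: THF, 0 °C to rt
Reagents that add atoms: none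
Why: Nucleophilic substitution at silicon by the alkynyl Grignard reagent gives the alkynylsilane, whose benzyl group is the fluoride-labile trigger used in step 5.

Step 4
Reactants: 5 tert-butyl 2-(3-oxocyclobutyl)acetate; 8 benzyldimethyl(prop-1-yn-1-yl)silane
Product: 9 tert-butyl 2-[(1S)-3-(benzyldimethylsilyl)-4-methyl-5-oxocyclohex-3-en-1-yl]acetate
Conditions: Ni(cod)2 (10 mol%), BINOL-derived phosphoramidite bearing an N,N-bis(1-phenylethyl)amino group (20 mol%; diastereomer with both benzylic centres unlike the axis, enantiomer chosen for the 1S configuration of 9), toluene, 90 °C, slow addition of 8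
Reagents that add atoms: none
Why: Proposed new method: the closest known reaction type is the nickel-catalysed intermolecular insertion of internal alkynes into the acyl–carbon bond of 3-substituted cyclobutanones with achiral phosphines, and the new element is the choice between two enantiotopic bonds by a chiral monodentate P-ligand, which has precedent in the intramolecular alkene insertion into cyclobutanones. Zerovalent nickel should join the carbonyl of 5 and alkyne 8 by oxidative cyclisation to a spiro oxanickelacyclopentene, the C5–C4 bond forming at the methyl-bearing alkyne carbon while the silyl-bearing carbon stays on nickel (the usual orientation for silylalkynes), and ring strain then drives β-carbon elimination of one C5–CH2 bond to a seven-membered nickelacycle. C(sp2)–C(sp3) reductive elimination forms C3–C2 and completes the six-membered ring, so the carbocycle arises by two-carbon ring expansion of the four-membered ring (formal [4+2]) and not by a separate cyclisation. The single new stereocentre, C1, is created because the ligand on nickel decides which of the two enantiotopic C5–CH2 bonds migrates in the β-carbon elimination. The step needs alkyne regiocontrol, secured by the silyl group, enantiotopic-bond control, asked of the ligand, and chemoselectivity over alkyne oligomerisation, secured by slow addition of 8, while the ester is inert.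

Step 5
Reactants: 9 tert-butyl 2-[(1S)-3-(benzyldimethylsilyl)-4-methyl-5-oxocyclohex-3-en-1-yl]acetate
Product: 10 tert-butyl 2-[(1S)-4-methyl-5-oxocyclohex-3-en-1-yl]acetate
Conditions: Bu4NF, wet THF, 0 °C to rt
Reagents that add atoms: none
Why: Fluoride-triggered protodesilylation of an alkenyl(benzyl)dimethylsilane, in which fluoride cleaves the benzyl–silicon bond and the resulting fluorosilane is protonolysed at the vinylic carbon, should leave hydrogen at C3 without touching C1.

Step 6
Reactants: 10 tert-butyl 2-[(1S)-4-methyl-5-oxocyclohex-3-en-1-yl]acetate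
Product: 12 tert-butyl 2-[(1R,6R)-6-bromo-4-methyl-5-oxocyclohex-3-en-1-yl]acetate, via silyl dienol ether 11 (not isolated)
Conditions: LiN(iPr)2 (LDA), THF, −78 °C; Me3SiCl; then NBS, THF, −78 to 0 °C
Reagents that add atoms: N-bromosuccinimide, O=C1CCC(=O)N1Br; chlorotrimethylsilane, C[Si](C)(C)Cl (atoms kept only in 11)
Why: Kinetic deprotonation of the enone at C6 (α′) and silylation give the cross-conjugated silyl dienol ether, whose electrophilic bromination should occur anti to the C1 arm and place bromine at C6 trans to it.

Step 7
Reactants: 12 tert-butyl 2-[(1R,6R)-6-bromo-4-methyl-5-oxocyclohex-3-en-1-yl]acetate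
Product: 14 (3aR,7aS)-6-methyl-3,3a,4,7a-tetrahydro-1-benzofuran-2,7-dione (cis-fused keto lactone), via bromo acid 13 (not isolated)
Conditions: CF3CO2H, CH2Cl2, 0 °C to rt; evaporation; NaHCO3, DMF, rt
Reagents that add atoms: none
Why: Acidolysis of the tert-butyl ester frees the acid, and the carboxylate should then displace the α-keto bromide in an intramolecular SN2 reaction (5-exo-tet) whose inversion puts the C6 oxygen cis to the C1 arm as a cis-fused γ-lactone, anti-periplanar E2 loss of HBr being impossible because Br and the C1 hydrogen are cis.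

Step 8
Reactants: 14 cis-fused keto lactone
Product: 15 (3aR,7R,7aS)-7-hydroxy-6-methyl-3a,4,7,7a-tetrahydro-1-benzofuran-2(3H)-one (C5 allylic alcohol)
Conditions: NaBH4, CeCl3·7H2O, MeOH, −78 °C
Reagents that add atoms: none
Why: Luche reduction should give clean 1,2-reduction of the enone with hydride entering anti to the C6–O bond (Felkin–Anh), so that the new C5 hydroxyl is cis to the C6 oxygen and the C1 arm.

Step 9
Reactants: 15 C5 allylic alcohol
Product: 16 epoxy alcohol, (1R,3R,4S,5S,6S): γ-lactone (C8 to O6) with 3,4-epoxide and 5-hydroxyl on the face of the C1 arm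
Conditions: VO(acac)2 (5 mol%), t-BuOOH, CH2Cl2, 0 °C to rt
Reagents that add atoms: tert-butyl hydroperoxide, CC(C)(C)OO
Why: Vanadium-catalysed hydroxyl-directed epoxidation of the cyclic allylic alcohol should deliver oxygen to the C3=C4 face syn to the C5 hydroxyl, which fixes C3 and C4 of the epoxide.

Step 10
Reactants: 16 epoxy alcohol
Product: 17 chlorohydrin diol lactone, (1S,3S,4S,5S,6S): 3-chloro trans to 4-hydroxyl, 4-, 5-hydroxyls and O6 all cis
Conditions: ClTi(OiPr)3 (chlorotitanium triisopropoxide), benzene, rt
Reagents that add atoms: chlorotitanium triisopropoxide, CC(C)O[Ti](Cl)(OC(C)C)OC(C)C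
Why: In this titanium-mediated opening of a 2,3-epoxy alcohol the C5 alkoxide and the epoxide oxygen chelate titanium and chloride should attack the distal secondary carbon C3 with inversion (trans-diaxial opening, Fürst–Plattner), giving the chlorohydrin with Cl trans to the new tertiary hydroxyl.

Step 11
Reactants: 18 angelic acid
Product: 19 angelic 2,4,6-trichlorobenzoic anhydride
Conditions: 2,4,6-trichlorobenzoyl chloride (1.0 equiv), Et3N (1.0 equiv), toluene, rt; filtration from Et3NHCl under argon; kept as a toluene stock solution, enough for steps 12 and 16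
Reagents that add atoms: 2,4,6-trichlorobenzoyl chloride, O=C(Cl)c1c(Cl)cc(Cl)cc1Cl
Why: Acylation of the triethylammonium carboxylate by the hindered aroyl chloride (first stage of the Yamaguchi esterification) should give the mixed anhydride, and the absence of a nucleophilic catalyst should keep the Z geometry of the angeloyl group.

Step 12
Reactants: 17 chlorohydrin diol lactone; 19 angelic 2,4,6-trichlorobenzoic anhydride
Product: 20 5-O-angelate of 17
Conditions: 19 (1.5 equiv), toluene, 75 °C
Reagents that add atoms: none
Why: Thermal acylation by the mixed anhydride (Yamaguchi-type esterification without a nucleophilic catalyst) should occur at the unhindered angeloyl carbonyl, keep the Z geometry and acylate the only secondary hydroxyl (C5), the tertiary C4 hydroxyl being unreactive and O6 being masked in the lactone.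

Step 13
Reactants: 20 5-O-angelate lactone
Product: 21 lactol (C8 hemiacetal, anomer mixture)
Conditions: iBu2AlH (2.2 equiv), CH2Cl2, −78 °C; potassium sodium tartrate work-up
Reagents that add atoms: none
Why: Diisobutylaluminium hydride at −78 °C should reduce the γ-lactone to the lactol through the stable tetrahedral aluminate, the hindered conjugated angelate of a secondary alcohol reacting much more slowly and one equivalent being taken up by the tertiary hydroxyl.

Step 14
Reactants: 21 lactol
Product: 22 α-methylene lactol (C7=CH2, in equilibrium with the 6-hydroxy enal)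
Conditions: 37% aq. HCHO, pyrrolidine (10 mol%), propionic acid (10 mol%), i-PrOH, 45 °C
Reagents that add atoms: formaldehyde, C=O
Why: Amine-catalysed α-methylenation (Mannich condensation with formaldehyde, then elimination of the amine) of the hydroxy aldehyde in equilibrium with the lactol should install the C7 methylene, and oxa-Michael re-closure by the C6 hydroxyl would be 5-endo-trig and is disfavoured (Baldwin).

Step 15
Reactants: 22 α-methylene lactol
Product: 23 (8S)-homoallylic alcohol (C8 allyl carbinol, free 4-, 6-, 8-hydroxyls, 5-O-angelate)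
Conditions: allyl-B(pin), (S)-TRIP [(S)-BINOL hydrogen phosphate with 3,3′-bis(2,4,6-triisopropylphenyl) groups] (5 mol%), toluene, −30 °C
Reagents that add atoms: allylboronic acid pinacol ester, C=CCB1OC(C)(C)C(C)(C)O1
Why: Chiral phosphoric acid-catalysed allylboration of the open 2-substituted acrolein form through a chair six-membered transition state should form C8–C9 and set C8 by catalyst-controlled face selection, releasing the C6 hydroxyl at the same time.

Step 16
Reactants: 23 (8S)-homoallylic alcohol; 19 angelic 2,4,6-trichlorobenzoic anhydride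
Product: 24 5,8-di-O-angelate with C8 allyl group
Conditions: 19 (1.2 equiv), toluene, 60 °C
Reagents that add atoms: none
Why: The same mixed-anhydride esterification should acylate the accessible C8 hydroxyl in preference to the axial C6 hydroxyl, which is flanked by C1 and the C5 ester, and to the tertiary C4 hydroxyl.

Step 17
Reactants: 24 5,8-di-O-angelate with C8 allyl group
Product: 25 5,8-di-O-angelate with C8 prenyl group
Conditions: second-generation Grubbs catalyst (5 mol%), 2-methylbut-2-ene/CH2Cl2, 40 °C
Reagents that add atoms: 2-methylbut-2-ene, CC=C(C)C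
Why: Olefin cross-metathesis of the monosubstituted allyl alkene with excess 2-methylbut-2-ene should give the prenyl group, since the 1,1-disubstituted C7 methylene and the electron-poor trisubstituted angelate alkenes are poor metathesis partners.

Step 18
Reactants: 25 5,8-di-O-angelate with C8 prenyl group
Product: 26 CNP0158207.1 (target)
Conditions: D-fructose-derived Shi ketone (1,2:4,5-di-O-isopropylidene-β-D-erythro-hexo-2,3-diulo-2,6-pyranose, 1 equiv), Oxone (2KHSO5·KHSO4·K2SO4), NaHCO3, Bu4NHSO4, MeCN/dimethoxymethane/aq. Na2EDTA, pH 7.5–8, 0 °C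
Reagents that add atoms: potassium peroxymonosulfate, [K+].[O-]S(=O)(=O)OO
Why: In the Shi asymmetric epoxidation the chiral dioxirane should epoxidise only the electron-rich trisubstituted alkene through the spiro transition state and set C10 under catalyst control, the near-neutral buffer keeping the chlorohydrin from closing to an epoxide.

**Compound list**

1 | tert-butyl but-3-enoate | C=CCC(=O)OC(C)(C)C | starting material
2 | trichloroacetyl chloride | O=C(Cl)C(Cl)(Cl)Cl | starting material
3 | dichloroketene | O=C=C(Cl)Cl | intermediate
4 | rac-tert-butyl 2-(2,2-dichloro-3-oxocyclobutyl)acetate | CC(C)(C)OC(=O)CC1CC(=O)C1(Cl)Cl | intermediate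
5 | tert-butyl 2-(3-oxocyclobutyl)acetate | CC(C)(C)OC(=O)CC1CC(=O)C1 | intermediate
6 | prop-1-yn-1-ylmagnesium bromide | CC#C[Mg]Br | starting material
7 | benzylchlorodimethylsilane | C[Si](C)(Cl)Cc1ccccc1 | starting material
8 | benzyldimethyl(prop-1-yn-1-yl)silane | CC#C[Si](C)(C)Cc1ccccc1 | intermediate
9 | tert-butyl 2-[(1S)-3-(benzyldimethylsilyl)-4-methyl-5-oxocyclohex-3-en-1-yl]acetate | CC(C)(C)OC(=O)C[C@H]1CC([Si](C)(C)Cc2ccccc2)=C(C)C(=O)C1 | intermediate
10 | tert-butyl 2-[(1S)-4-methyl-5-oxocyclohex-3-en-1-yl]acetate | CC(C)(C)OC(=O)C[C@H]1CC=C(C)C(=O)C1 | intermediate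
11 | tert-butyl 2-[(1R)-4-methyl-5-(trimethylsilyloxy)cyclohexa-3,5-dien-1-yl]acetate (silyl dienol ether) | CC(C)(C)OC(=O)C[C@H]1CC=C(C)C(O[Si](C)(C)C)=C1 | intermediate
12 | tert-butyl 2-[(1R,6R)-6-bromo-4-methyl-5-oxocyclohex-3-en-1-yl]acetate | CC(C)(C)OC(=O)C[C@H]1CC=C(C)C(=O)[C@@H]1Br | intermediate
13 | 2-[(1R,6R)-6-bromo-4-methyl-5-oxocyclohex-3-en-1-yl]acetic acid (bromo acid) | OC(=O)C[C@H]1CC=C(C)C(=O)[C@@H]1Br | intermediate
14 | (3aR,7aS)-6-methyl-3,3a,4,7a-tetrahydro-1-benzofuran-2,7-dione (cis-fused keto lactone) | O=C2C[C@H]1CC=C(C)C(=O)[C@H]1O2 | intermediate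
15 | (3aR,7R,7aS)-7-hydroxy-6-methyl-3a,4,7,7a-tetrahydro-1-benzofuran-2(3H)-one | O=C2C[C@H]1CC=C(C)[C@@H](O)[C@H]1O2 | intermediate
16 | epoxy alcohol, (1R,3R,4S,5S,6S) in carbocycle numbering: cis-fused γ-lactone with 3,4-epoxide and 5-OH syn to O6 | O=C2C[C@H]1C[C@H]3O[C@@]3(C)[C@@H](O)[C@H]1O2 | intermediate
17 | chlorohydrin diol lactone, (1S,3S,4S,5S,6S): 3-chloro, 4-hydroxy-4-methyl, 5-hydroxy, O6 in γ-lactone | O=C2C[C@H]1C[C@H](Cl)[C@@](C)(O)[C@@H](O)[C@H]1O2 | intermediate
18 | angelic acid, (Z)-2-methylbut-2-enoic acid | C/C=C(/C)C(=O)O | starting material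
19 | angelic 2,4,6-trichlorobenzoic anhydride | C/C=C(/C)C(=O)OC(=O)c1c(Cl)cc(Cl)cc1Cl | intermediate
20 | 5-O-angelate of chlorohydrin lactone 17 | O=C2C[C@H]1C[C@H](Cl)[C@@](C)(O)[C@@H](OC(=O)/C(C)=C\C)[C@H]1O2 | intermediate
21 | lactol of 20 (C8 hemiacetal, anomer mixture) | OC2C[C@H]1C[C@H](Cl)[C@@](C)(O)[C@@H](OC(=O)/C(C)=C\C)[C@H]1O2 | intermediate
22 | α-methylene lactol (C7=CH2; C8 hemiacetal, anomer mixture) | OC2C(=C)[C@H]1C[C@H](Cl)[C@@](C)(O)[C@@H](OC(=O)/C(C)=C\C)[C@H]1O2 | intermediate
23 | (8S)-homoallylic alcohol: C7 methylene, C8 allyl carbinol, 5-O-angelate, free 4-, 6-, 8-hydroxyls | C=C([C@H](CC=C)O)[C@H]1C[C@H](Cl)[C@@](C)(O)[C@@H](OC(=O)/C(C)=C\C)[C@H]1O | intermediate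
24 | 5,8-di-O-angelate with C8 allyl group | C=C([C@H](CC=C)OC(=O)/C(C)=C\C)[C@H]1C[C@H](Cl)[C@@](C)(O)[C@@H](OC(=O)/C(C)=C\C)[C@H]1O | intermediate
25 | 5,8-di-O-angelate with C8 prenyl group | C=C([C@H](CC=C(C)C)OC(=O)/C(C)=C\C)[C@H]1C[C@H](Cl)[C@@](C)(O)[C@@H](OC(=O)/C(C)=C\C)[C@H]1O | intermediate
26 | CNP0158207.1, (1R,3S,4S,5S,6S,8S,10R) in the numbering of the plan | C=C([C@H](C[C@H]1OC1(C)C)OC(=O)/C(C)=C\C)[C@H]1C[C@H](Cl)[C@@](C)(O)[C@@H](OC(=O)/C(C)=C\C)[C@H]1O | target

**Count and risks**

Total step count: 18. Longest linear sequence: 16 steps (steps 1, 2, 4–10 and 12–18; step 3 makes the alkyne partner and step 11 the acylating agent).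

Steps most likely to fail:

1. Step 4 (Proposed new method). What may go wrong: insufficient discrimination between the two enantiotopic C5–CH2 bonds in the β-carbon elimination (low enantiomeric purity), or alkyne oligomerisation outrunning insertion. Fallback with known chemistry, in which a chiral base sets the stereocentre before the ring expansion; it sets out from 5 and comes back at 14. Enantioselective deprotonation of 5 with lithium bis[(R)-1-phenylethyl]amide and Me3SiCl in situ (THF, −100 °C) would give the silyl enol ether F1. NBS would give the trans bromo cyclobutanone F2. CF3CO2H and then NaHCO3 would give, through the bromo acid F3, the cis-fused lactone cyclobutanone F4 by the same intramolecular displacement as in step 7. Insertion of 8 with Ni(cod)2 and the achiral phosphine PCy3 into the less hindered C5–CH2 bond would give the silyl keto lactone F5, and Bu4NF would give 14.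

2. Step 13. What may go wrong: over-reduction, with hydride attacking the angelate (loss of the C5 acyl group or conjugate reduction) in competition with the lactone. Fallback that reduces before esterifying; it sets out from 17 and comes back at 21. iBu2AlH on 17 would give the lactol triol F6. MeOH with pyridinium p-toluenesulfonate would give the methyl acetal F7. Angeloylation with the mixed anhydride 19 as in step 12 would give the C5 angelate F8, and hydrolysis of the acetal in aqueous acetic acid would give 21.

3. Step 15. What may go wrong: poor facial selectivity at C8, or sluggish addition because the aldehyde is largely masked as the lactol. Fallback that sets C8 by oxidation and reduction; it sets out from 22 and comes back at 23. Indium-mediated Barbier allylation (allyl bromide, In, THF/H2O) would give the C8 epimer mixture F9. MnO2 would oxidise only the allylic C8 alcohol to the α-methylene ketone F10. Corey–Bakshi–Shibata reduction ((R)-Me-CBS oxazaborolidine, catecholborane, toluene, −78 °C) would give 23.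

**Further compounds**

F1 | step 4 | tert-butyl 2-[3-(trimethylsilyloxy)cyclobut-2-en-1-yl]acetate, single enantiomer | CC(C)(C)OC(=O)C[C@H]1CC(O[Si](C)(C)C)=C1
F2 | step 4 | tert-butyl 2-(trans-2-bromo-3-oxocyclobutyl)acetate | CC(C)(C)OC(=O)C[C@H]1CC(=O)[C@@H]1Br
F3 | step 4 | 2-(trans-2-bromo-3-oxocyclobutyl)acetic acid | OC(=O)C[C@H]1CC(=O)[C@@H]1Br
F4 | step 4 | cis-fused 2-oxabicyclo[3.2.0]heptane-3,7-dione | O=C2C[C@H]1CC(=O)[C@H]1O2
F5 | step 4 | cis-fused keto lactone 14 carrying a benzyldimethylsilyl group at C3 | O=C2C[C@H]1CC([Si](C)(C)Cc3ccccc3)=C(C)C(=O)[C@H]1O2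
F6 | step 13 | lactol triol from 17 (C8 hemiacetal, anomer mixture) | OC2C[C@H]1C[C@H](Cl)[C@@](C)(O)[C@@H](O)[C@H]1O2
F7 | step 13 | methyl acetal of F6 | COC2C[C@H]1C[C@H](Cl)[C@@](C)(O)[C@@H](O)[C@H]1O2
F8 | step 13 | 5-O-angelate of methyl acetal F7 | COC2C[C@H]1C[C@H](Cl)[C@@](C)(O)[C@@H](OC(=O)/C(C)=C\C)[C@H]1O2
F9 | step 15 | C8 epimer mixture of homoallylic alcohol 23 | C=C(C(O)CC=C)[C@H]1C[C@H](Cl)[C@@](C)(O)[C@@H](OC(=O)/C(C)=C\C)[C@H]1O
F10 | step 15 | C8 ketone (α-methylene allyl ketone) | C=C(C(=O)CC=C)[C@H]1C[C@H](Cl)[C@@](C)(O)[C@@H](OC(=O)/C(C)=C\C)[C@H]1O
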